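The pyranone is cut at O1–C2 and C4–C4a. The O1–C2–C3–C4 chain of the flavanone is a β-aryloxy acyl unit, i.e. an opened 3,4-diaryl β-lactone, and ring A is a symmetric phloroglucinol whose oxygen and either ortho carbon form a 1,3-dinucleophile. In one flask a caesium phenoxide opens the lactone at its benzylic carbon with inversion (setting C2) and trifluoroacetic anhydride closes ring C by Friedel–Crafts acylation. The precursor is the cis-(3S,4S)-lactone with the brominated, O-benzylated ring D on C3 and the tert-butyl-carbonate-protected ring B on C4, made by an auxiliary syn-aldol and lactonisation; a Heck coupling and one Lewis-acid deprotection finish the route.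

Key step: step 6

Assumption: 2-(5-bromo-2-hydroxyphenyl)acetic acid, (S)-4-benzyl-1,3-oxazolidin-2-one, 4-formylphenyl acetate, 3,5-bis(benzyloxy)phenol and 2,4-dihydroxyacetophenone are bought as such.

Remark on stereochemistry: the descriptors were rederived from the target and are consistent along the chain (2S,3S)-syn aldol → (3S,4S)-cis lactone → (2S,3R)-anti acid → (2R,3S)-trans chromanone. C3 is α to the ketone and settles trans to C2, so only the benzylic centre (lactone C4, inverted to C2) has to be carried without loss.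

Remark on protection: ring B keeps a tert-butyl carbonate because it is the one electron-poor O-substituent that the final Lewis-acid step removes. It is put on after the basic auxiliary cleavage, and its exposure to a nucleophile and to acid is confined to the key step, where hindrance, stoichiometry and temperature protect it.

Step 1
Reactants: 1 2-(5-bromo-2-hydroxyphenyl)acetic acid
Product: 3 2-[2-(benzyloxy)-5-bromophenyl]acetic acid, via benzyl 2-[2-(benzyloxy)-5-bromophenyl]acetate 2 (not isolated)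
Conditions: BnBr (2.3 equiv), K2CO3, DMF, 60 °C; then 2 M NaOH, MeOH, 50 °C; aq. HCl to pH 2
Reagents that add atoms: benzyl bromide, BrCc1ccccc1; sodium hydroxide, [Na+].[OH-]
Why: Williamson O-alkylation of the phenoxide and the carboxylate (SN2), then saponification of the benzyl ester in the same flask, should leave the benzyl aryl ether and the free acid; no stereocentre is involved.

Step 2
Reactants: 3 2-[2-(benzyloxy)-5-bromophenyl]acetic acid; 4 (S)-4-benzyl-1,3-oxazolidin-2-one
Product: 6 (4S)-4-benzyl-3-{[2-(benzyloxy)-5-bromophenyl]acetyl}-1,3-oxazolidin-2-one, via 2-[2-(benzyloxy)-5-bromophenyl]acetic pivalic anhydride 5 (not isolated)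
Conditions: PivCl, Et3N, THF, −20 °C; then 4, LiCl, −20 °C → rt
Reagents that add atoms: none
Why: N-acylation of the oxazolidinone by the mixed pivalic anhydride under LiCl/Et3N activation (acyl substitution at the less hindered carbonyl) should give the imide without touching the auxiliary stereocentre.

Step 3
Reactants: 6 (4S)-4-benzyl-3-{[2-(benzyloxy)-5-bromophenyl]acetyl}-1,3-oxazolidin-2-one; 7 4-formylphenyl acetate
Product: 9 (4S)-3-{(2S,3S)-3-[4-(acetyloxy)phenyl]-2-[2-(benzyloxy)-5-bromophenyl]-3-hydroxypropanoyl}-4-benzyl-1,3-oxazolidin-2-one, via (4S)-4-benzyl-3-{(Z)-2-[2-(benzyloxy)-5-bromophenyl]-1-[(dibutylboranyl)oxy]ethenyl}-1,3-oxazolidin-2-one 8 (not isolated)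
Conditions: Bu2BOTf, iPr2NEt, CH2Cl2, 0 °C; then 7, −78 → 0 °C; pH 7 buffer/MeOH, MeOH co-evaporation (no peroxide)
Reagents that add atoms: none
Why: Evans syn-aldol reaction: the (Z)-boron enolate adds through a Zimmerman–Traxler chair to the aldehyde on the face remote from the auxiliary benzyl group, which should set both new centres (2S,3S, syn) under auxiliary control, while the aryl acetate is inert to the enolate and keeps ring B electron-poor.

Step 4
Reactants: 9 (4S)-3-{(2S,3S)-3-[4-(acetyloxy)phenyl]-2-[2-(benzyloxy)-5-bromophenyl]-3-hydroxypropanoyl}-4-benzyl-1,3-oxazolidin-2-one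
Product: 11 (2S,3S)-2-[2-(benzyloxy)-5-bromophenyl]-3-{4-[(tert-butoxycarbonyl)oxy]phenyl}-3-hydroxypropanoic acid, via dilithium (2S,3S)-2-[2-(benzyloxy)-5-bromophenyl]-3-hydroxy-3-(4-oxidophenyl)propanoate 10 (not isolated)
Conditions: LiOH, H2O2, THF/H2O, 0 °C; aq. Na2SO3; CH2Cl2 wash (returns 4); aqueous phase to pH 10, Boc2O, dioxane, 0 °C → rt; HCl to pH 3, 0 °C
Reagents that add atoms: hydrogen peroxide (as LiOOH), OO; di-tert-butyl dicarbonate, CC(C)(C)OC(=O)OC(=O)OC(C)(C)C
Why: Hydroperoxide cleavage of the exocyclic imide carbonyl (and of the aryl acetate) should free the carboxylate without epimerisation, and in water at pH 10 only the phenoxide is acylated by Boc2O (Schotten–Baumann-type carbonate formation), so the acid-sensitive p-hydroxybenzylic alcohol is never isolated.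

Step 5
Reactants: 11 (2S,3S)-2-[2-(benzyloxy)-5-bromophenyl]-3-{4-[(tert-butoxycarbonyl)oxy]phenyl}-3-hydroxypropanoic acid
Product: 13 (3S,4S)-3-[2-(benzyloxy)-5-bromophenyl]-4-{4-[(tert-butoxycarbonyl)oxy]phenyl}oxetan-2-one (cis), via (2S,3S)-2-[2-(benzyloxy)-5-bromophenyl]-3-{4-[(tert-butoxycarbonyl)oxy]phenyl}-3-hydroxypropanoic benzenesulfonic anhydride 12 (not isolated)
Conditions: PhSO2Cl, pyridine, 0 → 4 °C
Reagents that add atoms: none
Why: β-Lactonisation by carboxyl activation (sulfonyl chloride/pyridine, 4-exo-trig acyl substitution by the β-hydroxyl) breaks no bond at either stereocentre, so the syn acid should give the cis-(3S,4S)-lactone.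

Step 6
Reactants: 13 (3S,4S)-3-[2-(benzyloxy)-5-bromophenyl]-4-{4-[(tert-butoxycarbonyl)oxy]phenyl}oxetan-2-one; 14 3,5-bis(benzyloxy)phenol
Product: 18 (2R,3S)-5,7-bis(benzyloxy)-3-[2-(benzyloxy)-5-bromophenyl]-2-{4-[(tert-butoxycarbonyl)oxy]phenyl}chroman-4-one (trans), via caesium 3,5-bis(benzyloxy)phenoxide 15 (not isolated), via caesium (2S,3R)-3-[3,5-bis(benzyloxy)phenoxy]-2-[2-(benzyloxy)-5-bromophenyl]-3-{4-[(tert-butoxycarbonyl)oxy]phenyl}propanoate 16 (not isolated), via (2S,3R)-3-[3,5-bis(benzyloxy)phenoxy]-2-[2-(benzyloxy)-5-bromophenyl]-3-{4-[(tert-butoxycarbonyl)oxy]phenyl}propanoic trifluoroacetic anhydride 17 (not isolated)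
Conditions: 14 (1.05 equiv), CsOH·H2O (1.0 equiv), MeOH, then PhMe azeotrope to dryness; 13, MeCN, 0 °C → rt; then CH2Cl2, TFAA (2.5 equiv), −20 → 0 °C; cold aq. NaHCO3
Reagents that add atoms: none
Why: The caesium phenoxide attacks the benzylic C4 of the β-lactone in an SN2 alkyl–oxygen cleavage that releases the four-ring strain and gives the anti-β-aryloxy carboxylate, which TFAA converts into the acyl trifluoroacetate that acylates the phloroglucinol-type ring at either of its two equivalent ortho carbons. The closest known reaction types are the phenoxide opening of β-lactones to 3-aryloxypropanoic acids and the TFAA-mediated cyclodehydration of such acids to chroman-4-ones, here run in one flask on a 3,4-diaryl lactone. The pyranone closes by a six-membered intramolecular Friedel–Crafts acylation (6-exo-trig at the acyl carbon, C4–C4a bond). C2 is set by inversion of the lactone C4 centre (substrate control, 4S → 2R), C3 is carried over unchanged, and since C3 is α to the new ketone any C3 epimer formed on the way should equilibrate to the same trans-chromanone. The step needs alkyl–oxygen instead of acyl–oxygen cleavage: attack at the carbonyl is reversible whereas carboxylate formation is not, benzylic activation and the soft caesium phenoxide favour C4, the lactone enolate cannot β-eliminate because its C4–O bond is orthogonal to the enolate π system, and the electron-poor carbonate on ring B holds back ionisation and decarboxylation. The hindered tert-butyl carbonate resists acyl transfer to the phenoxide, no hydroxide or excess phenoxide is present, MeCN replaces DMF (which TFAA would activate), and the limited TFAA at or below 0 °C leaves only one equivalent of TFA, buffered by caesium trifluoroacetate, so the carbonate should survive.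

Step 7
Reactants: 19 2,4-dihydroxyacetophenone
Product: 20 1-[2,4-bis(benzyloxy)phenyl]ethan-1-one
Conditions: BnBr (2.4 equiv), K2CO3, KI (cat.), DMF, 70 °C
Reagents that add atoms: benzyl bromide, BrCc1ccccc1
Why: Williamson ether synthesis; DMF, iodide catalysis and warming should also alkylate the chelated 2-hydroxyl.

Step 8
Reactants: 20 1-[2,4-bis(benzyloxy)phenyl]ethan-1-one
Product: 21 1-[2,4-bis(benzyloxy)phenyl]prop-2-en-1-one
Conditions: (CH2O)n, iPr2NH·TFA, TFA (cat.), THF, reflux; BHT; used at once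
Reagents that add atoms: paraformaldehyde (formaldehyde), C=O
Why: Mannich-type α-methylenation of the methyl ketone (ammonium-salt-mediated addition to formaldehyde, then β-elimination of the amine) should give the aryl vinyl ketone, which is taken on without storage.

Step 9
Reactants: 18 (2R,3S)-5,7-bis(benzyloxy)-3-[2-(benzyloxy)-5-bromophenyl]-2-{4-[(tert-butoxycarbonyl)oxy]phenyl}chroman-4-one; 21 1-[2,4-bis(benzyloxy)phenyl]prop-2-en-1-one
Product: 22 (2R,3S)-5,7-bis(benzyloxy)-3-{2-(benzyloxy)-5-[(1E)-3-[2,4-bis(benzyloxy)phenyl]-3-oxoprop-1-en-1-yl]phenyl}-2-{4-[(tert-butoxycarbonyl)oxy]phenyl}chroman-4-one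
Conditions: Pd2(dba)3 (cat.), [HP(t-Bu)3]BF4 (cat.), Cy2NMe (1.2 equiv), 21 (1.5 equiv), 1,4-dioxane, rt → 40 °C
Reagents that add atoms: none
Why: Mizoroki–Heck reaction: oxidative addition of the aryl bromide to Pd(0)/P(t-Bu)3 near room temperature, syn-carbopalladation of the vinyl ketone and syn-β-hydride elimination should give the (E)-enone, while the hindered tertiary amine in dioxane is too weak a base to enolise C3 or open the pyranone, so C2 and C3 stay as set.

Step 10
Reactants: 22 (2R,3S)-5,7-bis(benzyloxy)-3-{2-(benzyloxy)-5-[(1E)-3-[2,4-bis(benzyloxy)phenyl]-3-oxoprop-1-en-1-yl]phenyl}-2-{4-[(tert-butoxycarbonyl)oxy]phenyl}chroman-4-one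
Product: 23 (2R,3S)-3-{5-[(1E)-3-(2,4-dihydroxyphenyl)-3-oxoprop-1-en-1-yl]-2-hydroxyphenyl}-5,7-dihydroxy-2-(4-hydroxyphenyl)chroman-4-one (CNP0272156.1)
Conditions: BCl3 (excess), C6HMe5, CH2Cl2, −78 → 0 °C; MeOH
Reagents that add atoms: none
Why: Lewis-acid dealkylation: BCl3 cleaves the five aryl benzyl ethers with pentamethylbenzene as a non-coordinating cation scavenger and, on warming, the tert-butyl carbonate (loss of CO2), under non-basic conditions that should leave the two stereocentres and the (E)-enone untouched.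

Compound list
1 | 2-(5-bromo-2-hydroxyphenyl)acetic acid | OC(=O)Cc1cc(Br)ccc1O | starting material
2 | benzyl 2-[2-(benzyloxy)-5-bromophenyl]acetate | O=C(Cc1cc(Br)ccc1OCc1ccccc1)OCc1ccccc1 | intermediate (not isolated)
3 | 2-[2-(benzyloxy)-5-bromophenyl]acetic acid | OC(=O)Cc1cc(Br)ccc1OCc1ccccc1 | intermediate
4 | (S)-4-benzyl-1,3-oxazolidin-2-one | O=C1OC[C@H](Cc2ccccc2)N1 | starting material
5 | 2-[2-(benzyloxy)-5-bromophenyl]acetic pivalic anhydride | CC(C)(C)C(=O)OC(=O)Cc1cc(Br)ccc1OCc1ccccc1 | intermediate (not isolated)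
6 | (4S)-4-benzyl-3-{[2-(benzyloxy)-5-bromophenyl]acetyl}-1,3-oxazolidin-2-one | O=C1OC[C@H](Cc2ccccc2)N1C(=O)Cc1cc(Br)ccc1OCc1ccccc1 | intermediate
7 | 4-formylphenyl acetate | CC(=O)Oc1ccc(C=O)cc1 | starting material
8 | (4S)-4-benzyl-3-{(Z)-2-[2-(benzyloxy)-5-bromophenyl]-1-[(dibutylboranyl)oxy]ethenyl}-1,3-oxazolidin-2-one | CCCCB(CCCC)O/C(=C\c1cc(Br)ccc1OCc1ccccc1)N1[C@@H](Cc2ccccc2)COC1=O | intermediate (not isolated)
9 | (4S)-3-{(2S,3S)-3-[4-(acetyloxy)phenyl]-2-[2-(benzyloxy)-5-bromophenyl]-3-hydroxypropanoyl}-4-benzyl-1,3-oxazolidin-2-one | Brc1ccc(OCc2ccccc2)c(c1)[C@H](C(=O)N1[C@@H](Cc2ccccc2)COC1=O)[C@H](O)c1ccc(OC(C)=O)cc1 | intermediate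
10 | dilithium (2S,3S)-2-[2-(benzyloxy)-5-bromophenyl]-3-hydroxy-3-(4-oxidophenyl)propanoate | [Li+].[Li+].Brc1ccc(OCc2ccccc2)c(c1)[C@H](C(=O)[O-])[C@H](O)c1ccc([O-])cc1 | intermediate (not isolated)
11 | (2S,3S)-2-[2-(benzyloxy)-5-bromophenyl]-3-{4-[(tert-butoxycarbonyl)oxy]phenyl}-3-hydroxypropanoic acid | Brc1ccc(OCc2ccccc2)c(c1)[C@H](C(=O)O)[C@H](O)c1ccc(OC(=O)OC(C)(C)C)cc1 | intermediate
12 | (2S,3S)-2-[2-(benzyloxy)-5-bromophenyl]-3-{4-[(tert-butoxycarbonyl)oxy]phenyl}-3-hydroxypropanoic benzenesulfonic anhydride | Brc1ccc(OCc2ccccc2)c(c1)[C@H](C(=O)OS(=O)(=O)c1ccccc1)[C@H](O)c1ccc(OC(=O)OC(C)(C)C)cc1 | intermediate (not isolated)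
13 | (3S,4S)-3-[2-(benzyloxy)-5-bromophenyl]-4-{4-[(tert-butoxycarbonyl)oxy]phenyl}oxetan-2-one (cis) | Brc1ccc(OCc3ccccc3)c([C@@H]2C(=O)O[C@@H]2c2ccc(OC(=O)OC(C)(C)C)cc2)c1 | intermediate
14 | 3,5-bis(benzyloxy)phenol | Oc1cc(OCc2ccccc2)cc(OCc2ccccc2)c1 | starting material
15 | caesium 3,5-bis(benzyloxy)phenoxide | [Cs+].[O-]c1cc(OCc2ccccc2)cc(OCc2ccccc2)c1 | intermediate (not isolated)
16 | caesium (2S,3R)-3-[3,5-bis(benzyloxy)phenoxy]-2-[2-(benzyloxy)-5-bromophenyl]-3-{4-[(tert-butoxycarbonyl)oxy]phenyl}propanoate (anti) | [Cs+].Brc1ccc(OCc2ccccc2)c(c1)[C@H](C(=O)[O-])[C@@H](Oc1cc(OCc2ccccc2)cc(OCc2ccccc2)c1)c1ccc(OC(=O)OC(C)(C)C)cc1 | intermediate (not isolated)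
17 | (2S,3R)-3-[3,5-bis(benzyloxy)phenoxy]-2-[2-(benzyloxy)-5-bromophenyl]-3-{4-[(tert-butoxycarbonyl)oxy]phenyl}propanoic trifluoroacetic anhydride | Brc1ccc(OCc2ccccc2)c(c1)[C@H](C(=O)OC(=O)C(F)(F)F)[C@@H](Oc1cc(OCc2ccccc2)cc(OCc2ccccc2)c1)c1ccc(OC(=O)OC(C)(C)C)cc1 | intermediate (not isolated)
18 | (2R,3S)-5,7-bis(benzyloxy)-3-[2-(benzyloxy)-5-bromophenyl]-2-{4-[(tert-butoxycarbonyl)oxy]phenyl}chroman-4-one (trans) | Brc1ccc(OCc4ccccc4)c([C@@H]2C(=O)c3c(OCc4ccccc4)cc(OCc4ccccc4)cc3O[C@H]2c2ccc(OC(=O)OC(C)(C)C)cc2)c1 | intermediate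
19 | 2,4-dihydroxyacetophenone | CC(=O)c1ccc(O)cc1O | starting material
20 | 1-[2,4-bis(benzyloxy)phenyl]ethan-1-one | CC(=O)c1ccc(OCc2ccccc2)cc1OCc1ccccc1 | intermediate
21 | 1-[2,4-bis(benzyloxy)phenyl]prop-2-en-1-one | C=CC(=O)c1ccc(OCc2ccccc2)cc1OCc1ccccc1 | intermediate
22 | (2R,3S)-5,7-bis(benzyloxy)-3-{2-(benzyloxy)-5-[(1E)-3-[2,4-bis(benzyloxy)phenyl]-3-oxoprop-1-en-1-yl]phenyl}-2-{4-[(tert-butoxycarbonyl)oxy]phenyl}chroman-4-one | O=C(/C=C/c1ccc(OCc5ccccc5)c([C@@H]2C(=O)c3c(OCc5ccccc5)cc(OCc5ccccc5)cc3O[C@H]2c2ccc(OC(=O)OC(C)(C)C)cc2)c1)c1ccc(OCc2ccccc2)cc1OCc1ccccc1 | intermediate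
23 | (2R,3S)-3-{5-[(1E)-3-(2,4-dihydroxyphenyl)-3-oxoprop-1-en-1-yl]-2-hydroxyphenyl}-5,7-dihydroxy-2-(4-hydroxyphenyl)chroman-4-one | O=C(/C=C/c1ccc(O)c([C@@H]2C(=O)c3c(O)cc(O)cc3O[C@H]2c2ccc(O)cc2)c1)c1ccc(O)cc1O | target

Total step count: 10. Longest linear sequence: 8 (steps 1–6, 9, 10); steps 7 and 8 form the side branch.

Steps most likely to fail

1. Step 6. The phenoxide may attack the lactone carbonyl, and retro-aldol cleavage of the resulting alkoxide would lose the configuration of the benzylic carbon. The carbonate may transfer from ring B to the phenoxide, which would trigger quinone-methide opening of the lactone. The lactone may decarboxylate, or the carbonate may be lost to acid during the acylation. The fallback forms the ether by Mitsunobu inversion instead of lactone opening and sets out from 11 and 14. Alkylation of the carboxylate (allyl bromide, KHCO3, DMF, rt) should give prop-2-en-1-yl (2S,3S)-2-[2-(benzyloxy)-5-bromophenyl]-3-{4-[(tert-butoxycarbonyl)oxy]phenyl}-3-hydroxypropanoate F1. A Mitsunobu reaction with 14 (PPh3, DIAD, toluene, 0 °C) should invert the benzylic carbinol and give prop-2-en-1-yl (2S,3R)-3-[3,5-bis(benzyloxy)phenoxy]-2-[2-(benzyloxy)-5-bromophenyl]-3-{4-[(tert-butoxycarbonyl)oxy]phenyl}propanoate F2. Neutral deallylation (Pd(PPh3)4 cat., PhSiH3, CH2Cl2, rt) should give (2S,3R)-3-[3,5-bis(benzyloxy)phenoxy]-2-[2-(benzyloxy)-5-bromophenyl]-3-{4-[(tert-butoxycarbonyl)oxy]phenyl}propanoic acid F3. With TFAA in CH2Cl2 at −20 → 0 °C, F3 forms 17, so the route is rejoined at 17 and 18.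

2. Step 9. The amine may enolise C3, and reversible β-elimination of the ring oxygen would erode the configuration at C2. The vinyl ketone may polymerise, or oxidative addition of the electron-rich bromide may be sluggish. The fallback replaces the Heck reaction by base-free vinylation and olefin metathesis and sets out from 18. A Stille coupling with tributyl(vinyl)stannane (Pd(PPh3)4, toluene, 90 °C, no base) should give (2R,3S)-5,7-bis(benzyloxy)-3-[2-(benzyloxy)-5-ethenylphenyl]-2-{4-[(tert-butoxycarbonyl)oxy]phenyl}chroman-4-one F4. Cross-metathesis of F4 with 21 (Hoveyda–Grubbs second-generation catalyst, CH2Cl2, 40 °C) should give the (E)-enone, rejoining the route at 22.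

3. Step 10. Cleavage of one of the six groups may stay incomplete. Benzyl or tert-butyl cations may alkylate the electron-rich rings. HCl may add to the 2′-hydroxychalcone, or the Lewis acid may cyclise it. The fallback builds the enone last by an acid-mediated Claisen–Schmidt condensation, so that no protected enone has to be deprotected; it sets out from 18 and 19. The ethenyl compound F4 (Stille coupling as in the fallback above) is cleaved oxidatively (OsO4 cat., NaIO4, THF/H2O, rt) to 4-(benzyloxy)-3-[(2R,3S)-5,7-bis(benzyloxy)-2-{4-[(tert-butoxycarbonyl)oxy]phenyl}-4-oxochroman-3-yl]benzaldehyde F5. BCl3/C6HMe5 (CH2Cl2, −78 → 0 °C) should remove the three benzyl groups and the carbonate to give 4-hydroxy-3-[(2R,3S)-5,7-dihydroxy-2-(4-hydroxyphenyl)-4-oxochroman-3-yl]benzaldehyde F6. Condensation of F6 with 19 (BF3·OEt2, 1,4-dioxane, rt) should give the (E)-chalcone directly, rejoining the route at the target 23.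

Further compounds
F1 | step 6 | prop-2-en-1-yl (2S,3S)-2-[2-(benzyloxy)-5-bromophenyl]-3-{4-[(tert-butoxycarbonyl)oxy]phenyl}-3-hydroxypropanoate | Brc1ccc(OCc2ccccc2)c(c1)[C@H](C(=O)OCC=C)[C@H](O)c1ccc(OC(=O)OC(C)(C)C)cc1
F2 | step 6 | prop-2-en-1-yl (2S,3R)-3-[3,5-bis(benzyloxy)phenoxy]-2-[2-(benzyloxy)-5-bromophenyl]-3-{4-[(tert-butoxycarbonyl)oxy]phenyl}propanoate | Brc1ccc(OCc2ccccc2)c(c1)[C@H](C(=O)OCC=C)[C@@H](Oc1cc(OCc2ccccc2)cc(OCc2ccccc2)c1)c1ccc(OC(=O)OC(C)(C)C)cc1
F3 | step 6 | (2S,3R)-3-[3,5-bis(benzyloxy)phenoxy]-2-[2-(benzyloxy)-5-bromophenyl]-3-{4-[(tert-butoxycarbonyl)oxy]phenyl}propanoic acid | Brc1ccc(OCc2ccccc2)c(c1)[C@H](C(=O)O)[C@@H](Oc1cc(OCc2ccccc2)cc(OCc2ccccc2)c1)c1ccc(OC(=O)OC(C)(C)C)cc1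
F4 | step 9 | (2R,3S)-5,7-bis(benzyloxy)-3-[2-(benzyloxy)-5-ethenylphenyl]-2-{4-[(tert-butoxycarbonyl)oxy]phenyl}chroman-4-one | C=Cc1ccc(OCc5ccccc5)c([C@@H]2C(=O)c3c(OCc5ccccc5)cc(OCc5ccccc5)cc3O[C@H]2c2ccc(OC(=O)OC(C)(C)C)cc2)c1
F5 | step 10 | 4-(benzyloxy)-3-[(2R,3S)-5,7-bis(benzyloxy)-2-{4-[(tert-butoxycarbonyl)oxy]phenyl}-4-oxochroman-3-yl]benzaldehyde | O=Cc1ccc(OCc5ccccc5)c([C@@H]2C(=O)c3c(OCc5ccccc5)cc(OCc5ccccc5)cc3O[C@H]2c2ccc(OC(=O)OC(C)(C)C)cc2)c1
F6 | step 10 | 4-hydroxy-3-[(2R,3S)-5,7-dihydroxy-2-(4-hydroxyphenyl)-4-oxochroman-3-yl]benzaldehyde | O=Cc1ccc(O)c([C@@H]2C(=O)c3c(O)cc(O)cc3O[C@H]2c2ccc(O)cc2)c1
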